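**Strategy**

Ring A (C1 the quaternary carbon, C2/C4/C6 oxygen-bearing, C3 the acid-chain carbon, C5 the ring B acyl carbon) is cut at C1–C6 and C2–C3 into a 2-alkyl-3-silyloxycyclobutenone carrying the protected acid chain and a silyl ynol ether carrying the lavandulyl chain. Their thermal benzannulation exploits the alternation of oxygens (C2, C4, C6) and carbon substituents around ring A: one operation builds the arene with both side chains in place, O2 and O4 silylated, and O6 as the sole free hydroxyl beside the sole unsubstituted carbon C5. Ring B is then closed on O6/C5, and C1 is dearomatised last by prenylation.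

Key step: step 11

**Remarks on the chemistry (assumptions)**

- Ring A numbering C1–C6 is used throughout; in chromene names C1 = C8, C2 = C7, C3 = C6, C4 = C5, C5 = C4a, C6 = C8a.
- Abbreviations: Lav = (2R)-5-methyl-2-(prop-1-en-2-yl)hex-4-en-1-yl; TIPS = tri(propan-2-yl)silyl.
- Both silyl groups are TIPS: smaller silyl ynol ethers tend to slip to C-silyl ketenes, the cyclobutenone silyl enol ether must survive zinc reduction, and both aryl silyl ethers are removed together later, so they need not differ.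
- The target side chain (2R) corresponds in space to (S)-lavandulol; only the CIP priorities change when CH2OH becomes CH2–C.
- The lipase is assumed to acylate (R)-lavandulol faster, so that the (S)-alcohol is the one recovered; if the preference were opposite, the acetate fraction would be saponified instead.
- (−)-Quinine is assumed to deliver the (2R,3S)-cis chromanone from the ortho-tigloylphenol; quinidine would be used if the sense were opposite.
- The facial sense of the chiral palladium catalyst at C1 cannot be predicted with confidence; the (1R,2R)-ligand is written and its mirror image would be used if the opposite face is preferred.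

**Route**

Step 1
Reactants: 1 (±)-lavandulol
Product: 2 (S)-lavandulol
Conditions: immobilised Candida antarctica lipase B, vinyl acetate, hexane, 25 °C, to ca. 60% conversion; chromatography
Reagents that add atoms: none
Why: Lipase-catalysed kinetic resolution by transesterification, in which the faster acylation of the (R)-alcohol should leave the (S)-alcohol, so the lavandulyl stereocentre is selected here and not created.

Step 2
Reactants: 2 (S)-lavandulol
Product: 4 trimethyl[(4R)-7-methyl-4-(prop-1-en-2-yl)oct-6-en-1-yn-1-yl]silane, via lavandulyl triflate 3 (not isolated)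
Conditions: Tf2O, 2,6-lutidine, CH2Cl2, −78 °C; then LiC≡CSiMe3 (from Me3SiC≡CH, n-BuLi; 3 equiv), THF/DMPU, −78 → −20 °C
Reagents that add atoms: trimethylsilylacetylene, C#C[Si](C)(C)C
Why: SN2 alkynylation of a primary triflate by a lithium acetylide, fast enough at low temperature that elimination towards the allylic beta-hydrogen should not compete, and the stereocentre is not touched.

Step 3
Reactants: 4 trimethyl[(4R)-7-methyl-4-(prop-1-en-2-yl)oct-6-en-1-yn-1-yl]silane
Product: 5 (4R)-7-methyl-4-(prop-1-en-2-yl)oct-6-en-1-yne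
Conditions: K2CO3, MeOH, 25 °C
Reagents that add atoms: none
Why: Methoxide-mediated protodesilylation of an alkynylsilane, which leaves the alkenes and the stereocentre alone.

Step 4
Reactants: 5 (4R)-7-methyl-4-(prop-1-en-2-yl)oct-6-en-1-yne
Product: 7 {[(4R)-7-methyl-4-(prop-1-en-2-yl)oct-6-en-1-yn-1-yl]oxy}tri(propan-2-yl)silane, via lithium ynolate 6 (not isolated)
Conditions: n-BuLi, THF, −78 °C; t-BuOOLi (from t-BuOOH, LiN(SiMe3)2), −78 → 0 °C; i-Pr3SiOTf, −78 °C
Reagents that add atoms: tert-butyl hydroperoxide, CC(C)(C)OO; triisopropylsilyl trifluoromethanesulfonate, CC(C)[Si](C(C)C)(C(C)C)OS(=O)(=O)C(F)(F)F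
Why: Oxidation of the lithium acetylide by lithium tert-butyl peroxide gives the ynolate, which the bulky silyl triflate traps on oxygen to give a thermally robust silyl ynol ether.

Step 5
Reactants: 8 (4S)-4-benzyl-1,3-oxazolidin-2-one; 9 pentanoyl chloride
Product: 10 (4S)-4-benzyl-3-pentanoyl-1,3-oxazolidin-2-one
Conditions: n-BuLi, THF, −78 °C; then 9, −78 → 0 °C
Reagents that add atoms: none
Why: N-acylation of the lithiated oxazolidinone by the acid chloride.

Step 6
Reactants: 10 (4S)-4-benzyl-3-pentanoyl-1,3-oxazolidin-2-one; 11 tert-butyl bromoacetate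
Product: 12 tert-butyl (3R)-3-{[(4S)-4-benzyl-2-oxo-1,3-oxazolidin-3-yl]carbonyl}hexanoate
Conditions: NaN(SiMe3)2, THF, −78 °C; then 11, −78 → −40 °C
Reagents that add atoms: none
Why: Evans asymmetric alkylation, in which the chelated Z-sodium enolate is alkylated on the face opposite the benzyl group and so sets the acid-chain stereocentre as R.

Step 7
Reactants: 12 tert-butyl (3R)-3-{[(4S)-4-benzyl-2-oxo-1,3-oxazolidin-3-yl]carbonyl}hexanoate
Product: 13 4-tert-butyl 1-methyl (2R)-2-propylbutanedioate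
Conditions: MeMgBr, MeOH, CH2Cl2, 0 °C
Reagents that add atoms: methanol, CO
Why: Transesterification of the N-acyloxazolidinone by bromomagnesium methoxide at the exocyclic carbonyl, under which the tert-butyl ester is inert and the alpha-stereocentre is not enolised.

Step 8
Reactants: 13 4-tert-butyl 1-methyl (2R)-2-propylbutanedioate
Product: 16 tert-butyl (3R)-3-propyl-5-{[tri(propan-2-yl)silyl]oxy}pent-4-ynoate, via dibromomethyl ketone 14 (not isolated), via lithium ynolate 15 (not isolated)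
Conditions: CH2Br2, lithium 2,2,6,6-tetramethylpiperidide, THF, −78 °C; then 13; LiN(SiMe3)2 (2.2 equiv); n-BuLi, −78 → 25 °C; i-Pr3SiCl, −78 → 0 °C
Reagents that add atoms: dibromomethane, BrCBr; chlorotriisopropylsilane, CC(C)[Si](Cl)(C(C)C)C(C)C
Why: Kowalski ynolate synthesis: dibromomethyllithium adds to the methyl ester (the tert-butyl ester is hindered and is masked as its enolate by the extra amide base), bromine–lithium exchange on the dibromo-enolate triggers a carbenoid 1,2-shift of the alpha-carbon with retention, and the bulky silyl chloride silylates the ynolate on oxygen.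

Step 9
Reactants: 16 tert-butyl (3R)-3-propyl-5-{[tri(propan-2-yl)silyl]oxy}pent-4-ynoate
Product: 17 tert-butyl (3R)-3-{3,3-dichloro-4-oxo-2-{[tri(propan-2-yl)silyl]oxy}cyclobut-1-en-1-yl}hexanoate
Conditions: Cl2CHCOCl, Et3N (slow addition), Et2O, 0 → 25 °C
Reagents that add atoms: dichloroacetyl chloride, O=C(Cl)C(Cl)Cl
Why: [2+2] cycloaddition of the electron-rich ynol ether with dichloroketene made in the flask, in which the nucleophilic beta-carbon bonds to the ketene carbonyl carbon and fixes the 2-alkyl-3-silyloxy pattern.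

Step 10
Reactants: 17 tert-butyl (3R)-3-{3,3-dichloro-4-oxo-2-{[tri(propan-2-yl)silyl]oxy}cyclobut-1-en-1-yl}hexanoate
Product: 18 tert-butyl (3R)-3-{4-oxo-2-{[tri(propan-2-yl)silyl]oxy}cyclobut-1-en-1-yl}hexanoate
Conditions: Zn, AcOH, TMEDA, EtOH, 0 → 25 °C
Reagents that add atoms: none
Why: Zinc reduction of the alpha,alpha-dichloroketone unit under amine-buffered acetic acid, the standard dechlorination of 4,4-dichlorocyclobutenones, which should spare the vinylogous silyl ester and the tert-butyl ester.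

Step 11
Reactants: 18 tert-butyl (3R)-3-{4-oxo-2-{[tri(propan-2-yl)silyl]oxy}cyclobut-1-en-1-yl}hexanoate; 7 {[(4R)-7-methyl-4-(prop-1-en-2-yl)oct-6-en-1-yn-1-yl]oxy}tri(propan-2-yl)silane
Product: 23 tert-butyl (3R)-3-{4-hydroxy-3-Lav-2,6-bis(TIPS-oxy)phenyl}hexanoate, via vinylketene 19 (not isolated), via vinylcyclobutenone 20 (not isolated), via dienylketene 21 (not isolated), via cyclohexadienone 22 (not isolated)
Conditions: 18 (1.0 equiv), 7 (1.3 equiv), toluene (0.4 M), 80 °C then 110 °C, sealed tube, argon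
Reagents that add atoms: none
Why: Thermal four-electron ring opening of 18 gives vinylketene 19, whose carbonyl carbon (future C6) bonds to the nucleophilic beta-carbon of ynol ether 7 (future C1) while its alpha-carbon (C3) bonds to the silyloxy carbon (C2) in a [2+2] cycloaddition, and the vinylcyclobutenone 20 reopens to dienylketene 21. Ring A then closes by thermal disrotatory six-electron electrocyclisation (C5–C6 bond) to dienone 22, which tautomerises to the phenol. This is the Danheiser benzannulation of a cyclobutenone with a siloxyalkyne. No stereocentre is created (the quaternary carbon of 20 is lost on ring opening) and the two existing ones are remote from the reacting atoms. The step needs regiocontrol in the [2+2] event and chemoselectivity over the lavandulyl alkenes, and the polarisation of the ynol ether together with its far higher ketenophilicity should secure both. The result is the O/C alternation of ring A with O6–H free beside C5–H and O2 and O4 as silyl ethers.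

Step 12
Reactants: 23 tert-butyl (3R)-3-{4-hydroxy-3-Lav-2,6-bis(TIPS-oxy)phenyl}hexanoate; 24 (2E)-2-methylbut-2-enoyl chloride (tigloyl chloride)
Product: 25 4-[(3R)-1-tert-butoxy-1-oxohexan-3-yl]-2-Lav-3,5-bis(TIPS-oxy)phenyl (2E)-2-methylbut-2-enoate
Conditions: pyridine, DMAP (cat.), CH2Cl2, 0 → 25 °C
Reagents that add atoms: none
Why: DMAP-catalysed O-acylation of the single free phenol, with pyridine as base to avoid ketene formation and deconjugation of the tigloyl unit.

Step 13
Reactants: 25 4-[(3R)-1-tert-butoxy-1-oxohexan-3-yl]-2-Lav-3,5-bis(TIPS-oxy)phenyl (2E)-2-methylbut-2-enoate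
Product: 26 tert-butyl (3R)-3-{4-hydroxy-3-Lav-5-[(2E)-2-methylbut-2-enoyl]-2,6-bis(TIPS-oxy)phenyl}hexanoate
Conditions: hν (254 nm, quartz), degassed cyclohexane (0.01 M), 25 °C
Reagents that add atoms: none
Why: Photo-Fries rearrangement, in which homolysis of the aryl O–acyl bond and in-cage recombination can only be productive at C5 (C1 and C3, the other ortho and the para position, are blocked), giving a chelated ortho-hydroxyaryl enone that acts as a photostable internal filter.

Step 14
Reactants: 26 tert-butyl (3R)-3-{4-hydroxy-3-Lav-5-[(2E)-2-methylbut-2-enoyl]-2,6-bis(TIPS-oxy)phenyl}hexanoate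
Product: 27 tert-butyl (3R)-3-{(2R,3S)-2,3-dimethyl-8-Lav-4-oxo-5,7-bis(TIPS-oxy)-3,4-dihydro-2H-chromen-6-yl}hexanoate
Conditions: (−)-quinine (20 mol %), chlorobenzene, 25 °C
Reagents that add atoms: none
Why: Cinchona-alkaloid-catalysed intramolecular oxa-Michael addition of an ortho-tigloylphenol, in which the catalyst should guide O6 to one face of the enone beta-carbon (O-bearing carbon R) and kinetic protonation of the enol gives the 2,3-cis isomer (3S), while the silyl group on O4 leaves O6 as the only oxygen able to close ring B.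

Step 15
Reactants: 27 tert-butyl (3R)-3-{(2R,3S)-2,3-dimethyl-8-Lav-4-oxo-5,7-bis(TIPS-oxy)-3,4-dihydro-2H-chromen-6-yl}hexanoate
Product: 28 tert-butyl (3R)-3-{(2R,3S)-5,7-dihydroxy-2,3-dimethyl-8-Lav-4-oxo-3,4-dihydro-2H-chromen-6-yl}hexanoate
Conditions: Bu4NF, AcOH (1:1), THF, 0 °C
Reagents that add atoms: none
Why: Fluoride cleavage of both aryl silyl ethers, buffered with acetic acid so that the cis-chromanone neither epimerises at its alpha-carbon nor opens by retro-oxa-Michael reaction.

Step 16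
Reactants: 28 tert-butyl (3R)-3-{(2R,3S)-5,7-dihydroxy-2,3-dimethyl-8-Lav-4-oxo-3,4-dihydro-2H-chromen-6-yl}hexanoate
Product: 29 tert-butyl (3R)-3-{(2R,3S,8R)-5-hydroxy-2,3-dimethyl-8-(3-methylbut-2-en-1-yl)-8-Lav-4,7-dioxo-3,4,7,8-tetrahydro-2H-chromen-6-yl}hexanoate
Conditions: Pd2(dba)3·CHCl3 (2.5 mol %), (1R,2R)-N,N'-bis(2-diphenylphosphinobenzoyl)cyclohexane-1,2-diamine (7.5 mol %), tert-butyl prenyl carbonate (1.2 equiv), THF, 0 → 25 °C
Reagents that add atoms: tert-butyl 3-methylbut-2-en-1-yl carbonate, CC(C)=CCOC(=O)OC(C)(C)C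
Why: Tsuji–Trost asymmetric allylic alkylation used as a dearomatisation, in which zerovalent palladium ionises the carbonate, the liberated tert-butoxide deprotonates the acidic O2–H, and the phenoxide attacks the unsubstituted prenyl terminus through C1, the less hindered ortho carbon (C3 carries an alpha-branched chain), with the chiral ligand relied on to choose the face that makes C1 (chromene C8) R.

Step 17
Reactants: 29 tert-butyl (3R)-3-{(2R,3S,8R)-5-hydroxy-2,3-dimethyl-8-(3-methylbut-2-en-1-yl)-8-Lav-4,7-dioxo-3,4,7,8-tetrahydro-2H-chromen-6-yl}hexanoate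
Product: 31 (3R)-3-{(2R,3S,8R)-5-hydroxy-2,3-dimethyl-8-(3-methylbut-2-en-1-yl)-8-Lav-4,7-dioxo-3,4,7,8-tetrahydro-2H-chromen-6-yl}hexanoic acid (target), via bis(trimethylsilyl) derivative 30 (not isolated)
Conditions: Me3SiOTf, 2,6-lutidine, CH2Cl2, 0 °C; then pH 5 aqueous buffer
Reagents that add atoms: none
Why: Silyl-triflate-mediated conversion of the tert-butyl ester into a silyl ester with loss of isobutene under lutidine buffering, which avoids protic acid (prenyl/enol cyclisation) and aqueous base (epimerisation or opening of ring B), followed by hydrolysis of the silyl ester and silyl enol ether on mild aqueous work-up.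

**Compound list**

1 | (±)-lavandulol, rac-5-methyl-2-(prop-1-en-2-yl)hex-4-en-1-ol | C=C(C)C(CO)CC=C(C)C | starting material
2 | (S)-lavandulol | C=C(C)[C@H](CC=C(C)C)CO | intermediate
3 | (2S)-5-methyl-2-(prop-1-en-2-yl)hex-4-en-1-yl trifluoromethanesulfonate (not isolated) | C=C(C)[C@H](CC=C(C)C)COS(=O)(=O)C(F)(F)F | intermediate
4 | trimethyl[(4R)-7-methyl-4-(prop-1-en-2-yl)oct-6-en-1-yn-1-yl]silane | C=C(C)[C@H](CC=C(C)C)CC#C[Si](C)(C)C | intermediate
5 | (4R)-7-methyl-4-(prop-1-en-2-yl)oct-6-en-1-yne | C=C(C)[C@H](CC=C(C)C)CC#C | intermediate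
6 | lithium (4R)-7-methyl-4-(prop-1-en-2-yl)oct-6-en-1-yn-1-olate (not isolated) | C=C(C)[C@H](CC=C(C)C)CC#C[O-].[Li+] | intermediate
7 | {[(4R)-7-methyl-4-(prop-1-en-2-yl)oct-6-en-1-yn-1-yl]oxy}tri(propan-2-yl)silane | C=C(C)[C@H](CC=C(C)C)CC#CO[Si](C(C)C)(C(C)C)C(C)C | intermediate
8 | (4S)-4-benzyl-1,3-oxazolidin-2-one | O=C1N[C@@H](Cc2ccccc2)CO1 | starting material
9 | pentanoyl chloride | CCCCC(=O)Cl | starting material
10 | (4S)-4-benzyl-3-pentanoyl-1,3-oxazolidin-2-one | CCCCC(=O)N1[C@@H](Cc2ccccc2)COC1=O | intermediate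
11 | tert-butyl bromoacetate | CC(C)(C)OC(=O)CBr | starting material
12 | tert-butyl (3R)-3-{[(4S)-4-benzyl-2-oxo-1,3-oxazolidin-3-yl]carbonyl}hexanoate | O=C([C@H](CCC)CC(=O)OC(C)(C)C)N1[C@@H](Cc2ccccc2)COC1=O | intermediate
13 | 4-tert-butyl 1-methyl (2R)-2-propylbutanedioate | COC(=O)[C@H](CCC)CC(=O)OC(C)(C)C | intermediate
14 | tert-butyl (3R)-5,5-dibromo-4-oxo-3-propylpentanoate (present as its lithium enolate; not isolated) | BrC(Br)C(=O)[C@H](CCC)CC(=O)OC(C)(C)C | intermediate
15 | lithium (3R)-5-tert-butoxy-5-oxo-3-propylpent-1-yn-1-olate (not isolated) | [Li+].[O-]C#C[C@H](CCC)CC(=O)OC(C)(C)C | intermediate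
16 | tert-butyl (3R)-3-propyl-5-{[tri(propan-2-yl)silyl]oxy}pent-4-ynoate | CC(C)[Si](C(C)C)(C(C)C)OC#C[C@H](CCC)CC(=O)OC(C)(C)C | intermediate
17 | tert-butyl (3R)-3-{3,3-dichloro-4-oxo-2-{[tri(propan-2-yl)silyl]oxy}cyclobut-1-en-1-yl}hexanoate | O=C1C(Cl)(Cl)C(O[Si](C(C)C)(C(C)C)C(C)C)=C1[C@H](CCC)CC(=O)OC(C)(C)C | intermediate
18 | tert-butyl (3R)-3-{4-oxo-2-{[tri(propan-2-yl)silyl]oxy}cyclobut-1-en-1-yl}hexanoate | O=C1CC(O[Si](C(C)C)(C(C)C)C(C)C)=C1[C@H](CCC)CC(=O)OC(C)(C)C | intermediate
19 | vinylketene, tert-butyl (3R)-3-(1-oxo-3-{[tri(propan-2-yl)silyl]oxy}buta-1,3-dien-2-yl)hexanoate (not isolated) | O=C=C([C@H](CCC)CC(=O)OC(C)(C)C)C(=C)O[Si](C(C)C)(C(C)C)C(C)C | intermediate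
20 | vinylcyclobutenone, tert-butyl (3R)-3-{3-Lav-4-oxo-2-(TIPS-oxy)-1-[1-(TIPS-oxy)ethenyl]cyclobut-2-en-1-yl}hexanoate, both configurations at the ring quaternary carbon (not isolated) | C=C(C)[C@H](CC=C(C)C)CC1=C(O[Si](C(C)C)(C(C)C)C(C)C)C(C(=C)O[Si](C(C)C)(C(C)C)C(C)C)([C@H](CCC)CC(=O)OC(C)(C)C)C1=O | intermediate
21 | dienylketene O=C=C(Lav)–C(OTIPS)=C(acid chain)–C(OTIPS)=CH2, ketene and vinyl cis on the central alkene (not isolated) | C=C(C)[C@H](CC=C(C)C)CC(=C=O)/C(O[Si](C(C)C)(C(C)C)C(C)C)=C(/[C@H](CCC)CC(=O)OC(C)(C)C)C(=C)O[Si](C(C)C)(C(C)C)C(C)C | intermediate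
22 | cyclohexadienone, tert-butyl (3R)-3-{5-Lav-4-oxo-2,6-bis(TIPS-oxy)cyclohexa-1,5-dien-1-yl}hexanoate (not isolated) | C=C(C)[C@H](CC=C(C)C)CC1=C(O[Si](C(C)C)(C(C)C)C(C)C)C([C@H](CCC)CC(=O)OC(C)(C)C)=C(O[Si](C(C)C)(C(C)C)C(C)C)CC1=O | intermediate
23 | tert-butyl (3R)-3-{4-hydroxy-3-Lav-2,6-bis(TIPS-oxy)phenyl}hexanoate | C=C(C)[C@H](CC=C(C)C)Cc1c(O)cc(O[Si](C(C)C)(C(C)C)C(C)C)c([C@H](CCC)CC(=O)OC(C)(C)C)c1O[Si](C(C)C)(C(C)C)C(C)C | intermediate
24 | (2E)-2-methylbut-2-enoyl chloride (tigloyl chloride) | C/C=C(\C)C(=O)Cl | starting material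
25 | 4-[(3R)-1-tert-butoxy-1-oxohexan-3-yl]-2-Lav-3,5-bis(TIPS-oxy)phenyl (2E)-2-methylbut-2-enoate | C=C(C)[C@H](CC=C(C)C)Cc1c(OC(=O)/C(C)=C/C)cc(O[Si](C(C)C)(C(C)C)C(C)C)c([C@H](CCC)CC(=O)OC(C)(C)C)c1O[Si](C(C)C)(C(C)C)C(C)C | intermediate
26 | tert-butyl (3R)-3-{4-hydroxy-3-Lav-5-[(2E)-2-methylbut-2-enoyl]-2,6-bis(TIPS-oxy)phenyl}hexanoate | C=C(C)[C@H](CC=C(C)C)Cc1c(O)c(C(=O)/C(C)=C/C)c(O[Si](C(C)C)(C(C)C)C(C)C)c([C@H](CCC)CC(=O)OC(C)(C)C)c1O[Si](C(C)C)(C(C)C)C(C)C | intermediate
27 | tert-butyl (3R)-3-{(2R,3S)-2,3-dimethyl-8-Lav-4-oxo-5,7-bis(TIPS-oxy)-3,4-dihydro-2H-chromen-6-yl}hexanoate | C=C(C)[C@H](CC=C(C)C)Cc1c2O[C@H](C)[C@H](C)C(=O)c2c(O[Si](C(C)C)(C(C)C)C(C)C)c([C@H](CCC)CC(=O)OC(C)(C)C)c1O[Si](C(C)C)(C(C)C)C(C)C | intermediate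
28 | tert-butyl (3R)-3-{(2R,3S)-5,7-dihydroxy-2,3-dimethyl-8-Lav-4-oxo-3,4-dihydro-2H-chromen-6-yl}hexanoate | C=C(C)[C@H](CC=C(C)C)Cc1c2O[C@H](C)[C@H](C)C(=O)c2c(O)c([C@H](CCC)CC(=O)OC(C)(C)C)c1O | intermediate
29 | tert-butyl (3R)-3-{(2R,3S,8R)-5-hydroxy-2,3-dimethyl-8-(3-methylbut-2-en-1-yl)-8-Lav-4,7-dioxo-3,4,7,8-tetrahydro-2H-chromen-6-yl}hexanoate | C=C(C)[C@H](CC=C(C)C)C[C@@]1(CC=C(C)C)C(=O)C([C@H](CCC)CC(=O)OC(C)(C)C)=C(O)C2=C1O[C@H](C)[C@H](C)C2=O | intermediate
30 | trimethylsilyl ester of the target with the C5 enol oxygen also trimethylsilylated (not isolated) | C=C(C)[C@H](CC=C(C)C)C[C@@]1(CC=C(C)C)C(=O)C([C@H](CCC)CC(=O)O[Si](C)(C)C)=C(O[Si](C)(C)C)C2=C1O[C@H](C)[C@H](C)C2=O | intermediate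
31 | (3R)-3-{(2R,3S,8R)-5-hydroxy-2,3-dimethyl-8-(3-methylbut-2-en-1-yl)-8-[(2R)-5-methyl-2-(prop-1-en-2-yl)hex-4-en-1-yl]-4,7-dioxo-3,4,7,8-tetrahydro-2H-chromen-6-yl}hexanoic acid | C=C(C)[C@H](CC=C(C)C)C[C@@]1(CC=C(C)C)C(=O)C([C@H](CCC)CC(=O)O)=C(O)C2=C1O[C@H](C)[C@H](C)C2=O | target

**Step count and risks**

Total: 17 steps. Longest linear sequence: 13 steps (steps 5–17); the lavandulyl branch (steps 1–4) joins at step 11.

Steps most likely to fail:

1. Step 16. The chiral catalyst may give poor facial selectivity at C1, and attack through C3 or through oxygen may compete. The fallback sets out from 28 and comes back at 29. It drops catalyst control for a classical alkylative dearomatisation: 28 is treated with one equivalent of NaOMe and prenyl bromide in MeOH at −10 °C, the single equivalent of base being consumed by the acidic phenol so that ring B is not exposed to free alkoxide. This would give 29 together with its C8 epimer, tert-butyl (3R)-3-{(2R,3S,8S)-5-hydroxy-2,3-dimethyl-8-(3-methylbut-2-en-1-yl)-8-Lav-4,7-dioxo-3,4,7,8-tetrahydro-2H-chromen-6-yl}hexanoate F1. The two diastereomers are separated by preparative HPLC and 29 continues to step 17.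

2. Step 13. The tigloyl double bond may photoisomerise, the acyl radical may escape the cage (photodeacylation back to 23), and conversion may stall as the product absorbs the light. The fallback sets out from 23 and comes back at 26, building the acyl group without light. Magnesium-mediated ortho-formylation (MgCl2, Et3N, paraformaldehyde, THF, 65 °C) can only occur at C5 and would give the salicylaldehyde tert-butyl (3R)-3-{3-formyl-4-hydroxy-5-Lav-2,6-bis(TIPS-oxy)phenyl}hexanoate F2. Addition of (E)-but-2-en-2-yllithium (from (E)-2-bromobut-2-ene and t-BuLi, THF, −78 °C, 2.2 equiv to allow for the phenol) would give the allylic benzylic alcohol tert-butyl (3R)-3-{4-hydroxy-3-[(2E)-1-hydroxy-2-methylbut-2-en-1-yl]-5-Lav-2,6-bis(TIPS-oxy)phenyl}hexanoate F3 as a mixture of carbinol epimers. Oxidation with MnO2 in CH2Cl2 then gives 26.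

3. Step 8. The organolithium reagents may attack the tert-butyl ester, or the methyl ester may be enolised before dibromomethyllithium adds, which would erode the configuration. The fallback sets out from 13 and comes back at 16, making the ynol ether from a terminal alkyne instead of an ester. i-Bu2AlH (toluene, −78 °C) reduces the methyl ester selectively to tert-butyl (3R)-3-formylhexanoate F4. Seyferth–Gilbert homologation in its Ohira–Bestmann form (dimethyl (1-diazo-2-oxopropyl)phosphonate, K2CO3, MeOH, 0 °C) gives tert-butyl (3R)-3-ethynylhexanoate F5. F5 is then deprotonated with one equivalent of n-BuLi at −78 °C, oxidised with t-BuOOLi and silylated with i-Pr3SiOTf as in step 4 to give 16.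

Further compounds
F1 | step 16 | tert-butyl (3R)-3-{(2R,3S,8S)-5-hydroxy-2,3-dimethyl-8-(3-methylbut-2-en-1-yl)-8-Lav-4,7-dioxo-3,4,7,8-tetrahydro-2H-chromen-6-yl}hexanoate | C=C(C)[C@H](CC=C(C)C)C[C@]1(CC=C(C)C)C(=O)C([C@H](CCC)CC(=O)OC(C)(C)C)=C(O)C2=C1O[C@H](C)[C@H](C)C2=O
F2 | step 13 | tert-butyl (3R)-3-{3-formyl-4-hydroxy-5-Lav-2,6-bis(TIPS-oxy)phenyl}hexanoate | C=C(C)[C@H](CC=C(C)C)Cc1c(O)c(C=O)c(O[Si](C(C)C)(C(C)C)C(C)C)c([C@H](CCC)CC(=O)OC(C)(C)C)c1O[Si](C(C)C)(C(C)C)C(C)C
F3 | step 13 | tert-butyl (3R)-3-{4-hydroxy-3-[(2E)-1-hydroxy-2-methylbut-2-en-1-yl]-5-Lav-2,6-bis(TIPS-oxy)phenyl}hexanoate (both carbinol epimers) | C=C(C)[C@H](CC=C(C)C)Cc1c(O)c(C(O)/C(C)=C/C)c(O[Si](C(C)C)(C(C)C)C(C)C)c([C@H](CCC)CC(=O)OC(C)(C)C)c1O[Si](C(C)C)(C(C)C)C(C)C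
F4 | step 8 | tert-butyl (3R)-3-formylhexanoate | O=C[C@H](CCC)CC(=O)OC(C)(C)C
F5 | step 8 | tert-butyl (3R)-3-ethynylhexanoate | C#C[C@H](CCC)CC(=O)OC(C)(C)C
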